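**Strategy.** Ferocaulidin is cut across ring B (drimane numbering: C3 carbinol, C4 CMe2, C5/C10 ring fusion, C11 the CH2O carbon on C9). The C6 ketone with the C7=C8 alkene is the retron of a C5=C6(OSi)–C7=C8 siloxydiene adding to a C9=C10 enal (C11 = CHO), and the C1–C4 chain linking C5 to C10 becomes ring A. One enantioselective, Lewis acid-catalysed intramolecular [4+2] cycloaddition therefore forms C5–C10 and C8–C9, closes rings A and B and sets C5, C8, C9 and C10. Its precursor is an achiral open-chain (2E,8Z,10E)-trienal carrying the C6 silyl dienol ether, the C4 gem-dimethyl group and a free C3 ketone. The adduct then needs only reduction, aryl ether formation and dehydrosilylation.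

Key step: step 9

Remarks before the steps.
- Positions are given in drimane numbering: ring A = C1–C5 and C10, ring B = C5–C10, methyl groups on C4 (two), C8 and C10.
- The target SMILES corresponds to (3S,5S,9R,10S): trans ring fusion, C11 cis to the C10 methyl, 3-OH axial on the face of H5. The intermediates below were checked against it.
- Design choice: C3 travels as an acetate and is oxidised, together with C11, only after the dienol ether is in place. The cyclisation substrate therefore has a free C3 ketone instead of a ketal, the enol ether survives to the last step, and the aldehyde is never exposed to enolising conditions.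
- Assumption: the (S)-oxazaborolidinium ion is taken to shield the enal face that is Si at C9. If the first run shows the opposite sense, the (R)-catalyst is used with nothing else changed.

Step 1
Reactants: 1 2,2-dimethylpent-4-enal; 2 2-(2-bromoethyl)-2-methyl-1,3-dioxolane
Product: 6 4,4-dimethyl-8-oxonon-1-en-5-yl acetate (racemic), via Grignard reagent 3 (not isolated), via magnesium alkoxide 4 (not isolated), via acetoxy dioxolane 5 (not isolated)
Conditions: 2, Mg, THF, 25 °C; 1, 0 °C; Ac2O, 0 °C → rt; then 2 M HCl, THF, rt
Reagents that add atoms: acetic anhydride CC(=O)OC(C)=O; water O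
Why: Grignard addition to a non-enolisable α-quaternary aldehyde, O-acylation of the magnesium alkoxide and acid hydrolysis of the methyl-ketone dioxolane in the work-up; the carbinol centre is formed racemic on purpose, because it is oxidised to the C3 ketone before the key step and the acetate only masks that ketone during the enolate chemistry.

Step 2
Reactants: 6 4,4-dimethyl-8-oxonon-1-en-5-yl acetate; 7 triethyl phosphonoacetate
Product: 9 ethyl (2E)-6-acetoxy-3,7,7-trimethyldeca-2,9-dienoate (racemic), via sodium phosphonate 8 (not isolated)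
Conditions: 7, NaH, THF, 0 °C; then 6, 0 → 40 °C
Reagents that add atoms: none
Why: Horner–Wadsworth–Emmons olefination of an unhindered methyl ketone under equilibrating conditions places the ester trans to the longer chain, so the (E)-enoate should predominate and the minor (Z)-isomer is removed by chromatography; acetate and terminal alkene are inert.

Step 3
Reactants: 9 ethyl (2E)-6-acetoxy-3,7,7-trimethyldeca-2,9-dienoate
Product: 10 ethyl (2E)-6-acetoxy-3,7,7-trimethyl-9-oxodec-2-enoate (racemic)
Conditions: PdCl2 (10 mol %), CuCl, O2 (1 atm), DMF/H2O 7:1, rt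
Reagents that add atoms: water O
Why: Tsuji–Wacker oxidation, in which Markovnikov hydroxypalladation of the only monosubstituted alkene gives the C6 methyl ketone while the trisubstituted enoate alkene and both esters do not react.

Step 4
Reactants: 10 ethyl (2E)-6-acetoxy-3,7,7-trimethyl-9-oxodec-2-enoate; 11 acetaldehyde
Product: 13 ethyl (2E)-6-acetoxy-11-hydroxy-3,7,7-trimethyl-9-oxododec-2-enoate (mixture of diastereomers), via lithium enolate 12 (not isolated)
Conditions: LiN(SiMe3)2, THF, −78 °C; 11, −78 °C; aq. NH4Cl
Reagents that add atoms: none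
Why: Directed aldol addition, in which LiN(SiMe3)2 deprotonates the methyl ketone at its methyl group (the neopentylic CH2 and the ester positions are slower) and the enolate adds to acetaldehyde; the new carbinol centre is uncontrolled and is destroyed in step 5.

Step 5
Reactants: 13 ethyl (2E)-6-acetoxy-11-hydroxy-3,7,7-trimethyl-9-oxododec-2-enoate
Product: 15 ethyl (2E,10E)-6-acetoxy-3,7,7-trimethyl-9-oxododeca-2,10-dienoate (racemic), via mesylate 14 (not isolated)
Conditions: MsCl, Et3N, CH2Cl2, 0 °C → rt
Reagents that add atoms: none
Why: Mesylation followed by E1cB elimination of the β-mesyloxy ketone gives the conjugated propenyl ketone, the (E)-alkene being the thermodynamic product.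

Step 6
Reactants: 15 ethyl (2E,10E)-6-acetoxy-3,7,7-trimethyl-9-oxododeca-2,10-dienoate
Product: 16 ethyl (2E,8Z,10E)-6-acetoxy-9-[(tert-butyldimethylsilyl)oxy]-3,7,7-trimethyldodeca-2,8,10-trienoate (racemic)
Conditions: TBSOTf, Et3N, CH2Cl2, −78 → 0 °C
Reagents that add atoms: tert-butyldimethylsilyl triflate CC(C)(C)[Si](C)(C)OS(=O)(=O)C(F)(F)F
Why: Soft enolisation (silyl triflate and amine), in which O-silylation of the ketone and deprotonation at its only α′ position, the C5 methylene, gives the cross-conjugated 2-silyloxydiene; the (Z)-enol ether is expected because it keeps the tert-alkyl C4 substituent away from the propenyl group (allylic strain), and the esters are not enolised at low temperature.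

Step 7
Reactants: 16 ethyl (2E,8Z,10E)-6-acetoxy-9-[(tert-butyldimethylsilyl)oxy]-3,7,7-trimethyldodeca-2,8,10-trienoate
Product: 17 (2E,8Z,10E)-9-[(tert-butyldimethylsilyl)oxy]-3,7,7-trimethyldodeca-2,8,10-triene-1,6-diol (racemic)
Conditions: i-Bu2AlH (5 equiv), CH2Cl2, −78 °C; aq. potassium sodium tartrate
Reagents that add atoms: none
Why: Aluminium hydride reduction at −78 °C converts the enoate into the allylic alcohol by 1,2-reduction and cleaves the acetate, while the silyl dienol ether is inert to i-Bu2AlH.

Step 8
Reactants: 17 (2E,8Z,10E)-9-[(tert-butyldimethylsilyl)oxy]-3,7,7-trimethyldodeca-2,8,10-triene-1,6-diol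
Product: 18 (2E,8Z,10E)-9-[(tert-butyldimethylsilyl)oxy]-3,7,7-trimethyl-6-oxododeca-2,8,10-trienal (achiral)
Conditions: Dess–Martin periodinane, pyridine, CH2Cl2, 0 °C → rt
Reagents that add atoms: none
Why: Dess–Martin oxidation under pyridine buffering takes the allylic alcohol to the (E)-enal and the hindered carbinol to the C3 ketone in one operation, which removes the only stereocentre and leaves the acid-sensitive dienol ether intact.

Step 9
Reactants: 18 (2E,8Z,10E)-9-[(tert-butyldimethylsilyl)oxy]-3,7,7-trimethyl-6-oxododeca-2,8,10-trienal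
Product: 19 (5S,8R,9R,10R)-6-[(tert-butyldimethylsilyl)oxy]-3-oxodrim-6-en-11-al (descriptors in drimane numbering; trans-fused, with 8-CH3, 9-CHO and 10-CH3 on one face and H5, H8, H9 on the other)
Conditions: (S)-3,3-diphenyl-1-(o-tolyl)tetrahydro-1H,3H-pyrrolo[1,2-c][1,3,2]oxazaborole (20 mol %), HN(SO2CF3)2 (18 mol %), CH2Cl2, −78 → −20 °C; Et3N quench
Reagents that add atoms: none
Why: Proposed new method: the triflimide-activated oxazaborolidinium ion binds the formyl oxygen (the formyl C–H being held by the ring oxygen), and the s-trans enal then reacts with the tethered 2-silyloxydiene in a concerted but asynchronous [4+2] event in which the enol ether carbon C5 bonds to the activated β-carbon C10 ahead of C8–C9. The closest known reaction types are Lewis acid-promoted type 1 intramolecular Diels–Alder reactions of deca-1,7,9-trienes and oxazaborolidinium-catalysed intermolecular cycloadditions of enals with 2-silyloxydienes; neither covers a β,β-disubstituted enal adding to a neopentylic diene terminus. Ring A closes through the C5–C10 bond over the four-carbon C1–C4 tether folded as a chair, and ring B is the cyclohexene of the cycloaddition, closed by C5–C10 and C8–C9. C9 relative to C10 is fixed by the (E)-enal (suprafacial addition keeps C11 cis to the C10 methyl); C5 and C8 are fixed by the endo position of the boron-bound formyl group together with the (Z)-enol ether and (E)-propenyl geometry, which put H5, H8 and H9 on one face and give the trans fusion; the absolute sense comes from the catalyst, whose aryl group blocks one enal face so that the diene adds to the face that is Re at C9. The step needs endo selectivity, enantioface selectivity and survival of the enol ether: the nucleophilic diene terminus is matched to the activated β-carbon, the C4 gem-dimethyl group and the sp2 C3 carbonyl favour the folded tether, and strictly aprotic conditions with an amine quench keep the silyl group on O6.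

Step 10
Reactants: 19 (5S,8R,9R,10R)-6-[(tert-butyldimethylsilyl)oxy]-3-oxodrim-6-en-11-al
Product: 20 (3S,5S,8S,9R,10S)-6-[(tert-butyldimethylsilyl)oxy]drim-6-ene-3,11-diol (3-OH axial, on the face of H5)
Conditions: LiBH(s-Bu)3 (3 equiv), THF, −78 °C; then H2O2, NaH2PO4/Na2HPO4 buffer (pH 7), 0 °C
Reagents that add atoms: none
Why: Hydride reduction with a bulky trialkylborohydride, in which the aldehyde gives the C11 alcohol and the C3 ketone is attacked along the equatorial trajectory (steric approach control), setting the axial (3S) alcohol, while the silyl enol ether is untouched.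

Step 11
Reactants: 20 (3S,5S,8S,9R,10S)-6-[(tert-butyldimethylsilyl)oxy]drim-6-ene-3,11-diol; 21 umbelliferone
Product: 22 7-{[(3S,5S,8S,9R,10S)-6-[(tert-butyldimethylsilyl)oxy]-3-hydroxydrim-6-en-11-yl]oxy}-2H-chromen-2-one
Conditions: PPh3, DIAD, THF, 0 °C → rt
Reagents that add atoms: none
Why: Mitsunobu etherification, in which the primary C11 alcohol is activated as its alkoxyphosphonium ion and displaced by the acidic phenol (pKa about 8), whereas the axial, neopentylic C3 alcohol is too hindered to react; no stereocentre is touched.

Step 12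
Reactants: 22 7-{[(3S,5S,8S,9R,10S)-6-[(tert-butyldimethylsilyl)oxy]-3-hydroxydrim-6-en-11-yl]oxy}-2H-chromen-2-one
Product: 23 ferocaulidin, (3S,5S,9R,10S)-3-hydroxy-11-[(2-oxo-2H-chromen-7-yl)oxy]drim-7-en-6-one
Conditions: Pd(OAc)2 (1.2 equiv), MeCN, rt → 40 °C
Reagents that add atoms: none
Why: Saegusa–Ito oxidation, in which the silyl enol ether transmetalates to a C7-bound divalent palladium enolate on the face opposite the C8 and C10 methyl groups and syn β-hydride elimination of H8, the only β-hydrogen, gives the 7-en-6-one and removes the surplus C8 stereocentre without base, so that C5, C9 and the aryl ether are preserved.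

**Compound list**

1 | 2,2-dimethylpent-4-enal | C=CCC(C)(C)C=O | starting material
2 | 2-(2-bromoethyl)-2-methyl-1,3-dioxolane | CC1(CCBr)OCCO1 | starting material
3 | [2-(2-methyl-1,3-dioxolan-2-yl)ethyl]magnesium bromide | CC1(CC[Mg]Br)OCCO1 | intermediate
4 | bromomagnesium 4,4-dimethyl-1-(2-methyl-1,3-dioxolan-2-yl)hept-6-en-3-olate (racemic) | CC1(CCC(O[Mg]Br)C(C)(C)CC=C)OCCO1 | intermediate
5 | 4,4-dimethyl-1-(2-methyl-1,3-dioxolan-2-yl)hept-6-en-3-yl acetate (racemic) | CC(=O)OC(CCC1(C)OCCO1)C(C)(C)CC=C | intermediate
6 | 4,4-dimethyl-8-oxonon-1-en-5-yl acetate (racemic) | CC(=O)CCC(OC(C)=O)C(C)(C)CC=C | intermediate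
7 | triethyl phosphonoacetate | CCOC(=O)CP(=O)(OCC)OCC | starting material
8 | sodium salt of triethyl phosphonoacetate | CCOC(=O)[CH-]P(=O)(OCC)OCC.[Na+] | intermediate
9 | ethyl (2E)-6-acetoxy-3,7,7-trimethyldeca-2,9-dienoate (racemic) | CCOC(=O)/C=C(\C)CCC(OC(C)=O)C(C)(C)CC=C | intermediate
10 | ethyl (2E)-6-acetoxy-3,7,7-trimethyl-9-oxodec-2-enoate (racemic) | CCOC(=O)/C=C(\C)CCC(OC(C)=O)C(C)(C)CC(C)=O | intermediate
11 | acetaldehyde | CC=O | starting material
12 | lithium enolate of 10 (methyl side) | CCOC(=O)/C=C(\C)CCC(OC(C)=O)C(C)(C)CC(=C)O[Li] | intermediate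
13 | ethyl (2E)-6-acetoxy-11-hydroxy-3,7,7-trimethyl-9-oxododec-2-enoate (mixture of diastereomers) | CCOC(=O)/C=C(\C)CCC(OC(C)=O)C(C)(C)CC(=O)CC(C)O | intermediate
14 | methanesulfonate of 13 | CCOC(=O)/C=C(\C)CCC(OC(C)=O)C(C)(C)CC(=O)CC(C)OS(C)(=O)=O | intermediate
15 | ethyl (2E,10E)-6-acetoxy-3,7,7-trimethyl-9-oxododeca-2,10-dienoate (racemic) | CCOC(=O)/C=C(\C)CCC(OC(C)=O)C(C)(C)CC(=O)/C=C/C | intermediate
16 | ethyl (2E,8Z,10E)-6-acetoxy-9-[(tert-butyldimethylsilyl)oxy]-3,7,7-trimethyldodeca-2,8,10-trienoate (racemic) | CCOC(=O)/C=C(\C)CCC(OC(C)=O)C(C)(C)/C=C(O[Si](C)(C)C(C)(C)C)/C=C/C | intermediate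
17 | (2E,8Z,10E)-9-[(tert-butyldimethylsilyl)oxy]-3,7,7-trimethyldodeca-2,8,10-triene-1,6-diol (racemic) | OC/C=C(\C)CCC(O)C(C)(C)/C=C(O[Si](C)(C)C(C)(C)C)/C=C/C | intermediate
18 | (2E,8Z,10E)-9-[(tert-butyldimethylsilyl)oxy]-3,7,7-trimethyl-6-oxododeca-2,8,10-trienal (achiral cyclisation precursor) | O=C/C=C(\C)CCC(=O)C(C)(C)/C=C(O[Si](C)(C)C(C)(C)C)/C=C/C | intermediate
19 | (5S,8R,9R,10R)-6-[(tert-butyldimethylsilyl)oxy]-3-oxodrim-6-en-11-al (drimane numbering, trans-fused) | C[C@@H]1C=C(O[Si](C)(C)C(C)(C)C)[C@@H]2C(C)(C)C(=O)CC[C@@]2(C)[C@@H]1C=O | intermediate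
20 | (3S,5S,8S,9R,10S)-6-[(tert-butyldimethylsilyl)oxy]drim-6-ene-3,11-diol | C[C@@H]1C=C(O[Si](C)(C)C(C)(C)C)[C@@H]2C(C)(C)[C@@H](O)CC[C@@]2(C)[C@@H]1CO | intermediate
21 | umbelliferone (7-hydroxy-2H-chromen-2-one) | O=c1ccc2ccc(O)cc2o1 | starting material
22 | 7-{[(3S,5S,8S,9R,10S)-6-[(tert-butyldimethylsilyl)oxy]-3-hydroxydrim-6-en-11-yl]oxy}-2H-chromen-2-one | C[C@@H]1C=C(O[Si](C)(C)C(C)(C)C)[C@@H]2C(C)(C)[C@@H](O)CC[C@@]2(C)[C@@H]1COc1ccc2ccc(=O)oc2c1 | intermediate
23 | ferocaulidin, (3S,5S,9R,10S)-3-hydroxy-11-[(2-oxo-2H-chromen-7-yl)oxy]drim-7-en-6-one | CC1=CC(=O)[C@@H]2C(C)(C)[C@@H](O)CC[C@@]2(C)[C@@H]1COc1ccc2ccc(=O)oc2c1 | target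

**Step count.** 12 steps in total; the longest linear sequence is 12 steps (from 1 or 2 to 23).

**Steps most likely to fail**

Step 9 (key cycloaddition).
- What may go wrong: the β,β-disubstituted enal may be activated too weakly for turnover at temperatures the catalyst tolerates. The asynchronous pathway may be intercepted after C5–C10 bond formation, by silyl transfer or by closure through the aldehyde oxygen, instead of closing C8–C9. Enantioface or endo selectivity may be eroded by an uncatalysed background reaction.
- Fallback (known chemistry), setting out from 18 and returning at 20: the trienal is cyclised without a chiral catalyst, by heating in toluene with BHT in a sealed tube (about 170 °C) or with Me2AlCl at low temperature, the established thermal and Lewis acid forms of the type 1 intramolecular Diels–Alder reaction. After removal of any cis-fused isomer this should give the racemic trans-fused keto aldehyde F1. Reduction with LiBH(s-Bu)3 as in step 10 would give the racemic diol F2, which is resolved by preparative chromatography on a chiral stationary phase; the (3S,5S,8S,9R,10S) enantiomer is 20.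

Step 11 (Mitsunobu etherification).
- What may go wrong: displacement at the β-branched C11, next to the quaternary C10, may be slow, so the alkoxyphosphonium ion is consumed by elimination or hydrazide alkylation and the alcohol is recovered.
- Fallback, setting out from 20 and returning at 22: the C11–O–aryl bond is made from the aryl side by palladium-catalysed C–O cross-coupling of the primary alcohol with 7-bromocoumarin (Pd2(dba)3, t-BuBrettPhos, Cs2CO3, toluene, 90 °C), so no substitution at the hindered carbon is needed. The hindered secondary alcohol should not compete, and the fallback passes through no new isolable compound (F0).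

Step 12 (Saegusa–Ito oxidation).
- What may go wrong: transmetalation of the hindered tert-butyldimethylsilyl enol ether may be slow, so protodesilylation to the saturated 6-ketone competes with dehydrogenation.
- Fallback, setting out from 22 and returning at 23: the enol ether is selenenylated with PhSeCl (CH2Cl2, −78 °C), expected on the face opposite the methyl groups, to give the α-phenylselanyl ketone F3. Oxidation with H2O2 (pyridine, CH2Cl2, 0 °C → rt) and syn elimination of the selenoxide toward H8, which is cis to selenium, would give 23.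

Further compounds
F1 | step 9 | racemic 6-[(tert-butyldimethylsilyl)oxy]-3-oxodrim-6-en-11-al (racemate of 19, both enantiomers written) | C[C@@H]1C=C(O[Si](C)(C)C(C)(C)C)[C@@H]2C(C)(C)C(=O)CC[C@@]2(C)[C@@H]1C=O.C[C@H]1C=C(O[Si](C)(C)C(C)(C)C)[C@H]2C(C)(C)C(=O)CC[C@]2(C)[C@H]1C=O
F2 | step 9 | racemic 6-[(tert-butyldimethylsilyl)oxy]drim-6-ene-3,11-diol (racemate of 20, both enantiomers written) | C[C@@H]1C=C(O[Si](C)(C)C(C)(C)C)[C@@H]2C(C)(C)[C@@H](O)CC[C@@]2(C)[C@@H]1CO.C[C@H]1C=C(O[Si](C)(C)C(C)(C)C)[C@H]2C(C)(C)[C@H](O)CC[C@]2(C)[C@H]1CO
F0 | step 11 | none | none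
F3 | step 12 | 7-{[3-hydroxy-6-oxo-7-(phenylselanyl)driman-11-yl]oxy}-2H-chromen-2-one (selenium on the face of H5, H8 and H9) | C[C@@H]1[C@@H]([Se]c3ccccc3)C(=O)[C@@H]2C(C)(C)[C@@H](O)CC[C@@]2(C)[C@@H]1COc1ccc2ccc(=O)oc2c1
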